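The readings are simulated with constants of no real substance, noise included.

94.9 % of target stands in the grey run at 5.00 min, from substrate and partner charged at 0.50 M and 0.50 M, and the new flask is reckoned from that reading.

common to all: substrate 0.50 M (in portions, 4)

| charge | partner | remark | time |
|---|---|---|---|
| grey | 0.50 M | run made earlier; portions every 8.0 s |  |
| flask | 1.00 M | the portions of substrate follow each other after 8.0 s, the first at the start | 50 min |

grey run (percent of the substrate charged)

| time / min | substrate / % | target / % | over-reaction product / % |
|---|---|---|---|
| 0.333 | 56.7 | 6.6 | 1.1 |
| 1.00 | 38.2 | 47.0 | 1.4 |
| 2.00 | 17.8 | 73.8 | 0.9 |
| 2.50 | 12.8 | 82.5 | 1.1 |
| 4.00 | 5.8 | 92.2 | 0.7 |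
| 5.00 | 3.7 | 94.9 | 1.4 |

(readings scatter by 1 percentage point)

* which holds at 50 min: what has brought the reaction to rest, or that it has not come to rest (forward and back rates have come level / it is still moving / all of the substrate has reacted)
* how much of the substrate has reacted by 50 min
* how much target there is at 50 min, in percent of the substrate charged
* how much over-reaction product there is at 50 min, in percent of the substrate charged

- the reaction counts as stopped when no species that holds the substrate changes by six tenths of a point or more over the second half of the time

The target column of the grey run, still climbing at its last row, gives the target per partner, the percent of target that one equivalent of partner has been seen to carry, 94.9 %, a reading with a scatter of 1 percentage point and a floor rather than a limit. Multiplied by the equivalents of a flask, it says how much target the partner charge can pay for. The new flask, with 2.00 equivalents, can pay for 190 %, which is more than the 100% the substrate allows, so by this reckoning substrate is the limiting reagent. The substrate column of the grey run, from 12.8 % at 2.50 min to 3.7 % at 5.00 min, reads as a half-life of 1.40 min, far shorter than the new flask's 50 min. The new flask's time holds 35.7 of these read half-lives, so by this reckoning substrate in that flask should fall below the scatter of the readings. The over-reaction column of the grey run stays between 0.7 % and 1.4 %, within that scatter, which suggests for the new flask about a point of over-reaction product and the remainder as target.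

The forecast gives for the flask: all of the substrate has reacted, with 100 % reacted (99 % to 100 %), 96 % of target (84 % to 98.5 %) and 3 % of over-reaction product (1 % to 15 %), this last higher than the reading used above. Of the substrate it says: “so no equilibrium is evident”.

The flask gives: all of the substrate has reacted, with 100 % reacted, 98.4 % of target and 1.56 % of over-reaction product.

    open intermediate + second intermediate → target (k = 1.10 /M/s)
    partner → second intermediate (k = 0.0140 /s)
    substrate ⇌ open intermediate (K = 0.770, k = 0.0280 /s)
    partner + target → over-reaction product (k = 4.40 × 10⁻⁴ /M/s)

The flask's 98.4 % of target stays under the 190 % that the target per partner of 94.9 % allowed. The surplus of partner in that flask does not remain as partner: at 25.0 min partner stands at 0 % of its charge, beside 0.492 M of second intermediate. The running short of partner is the main reason for the small over-reaction, since the same flask with that running short taken away gives 72.6 % of over-reaction product against 1.56 %.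

In the neighbour flask with 0.25 M of partner, 0.500 equiv, the target per partner, a floor, pays for 47.5 % of target. That neighbour flask gives 49.7 % of target, above that floor, with partner at 0 % of its charge and substrate at 28 %.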